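The route rests on cutting the central C15=C15' double bond, which splits the C40 chain into two C20 polyenyne halves differing only at C4' of ring B. One Wittig condensation joins the ring A ylide to the ring B aldehyde; the 15Z isomer formed alongside is the unhindered central cis bond and reverts to E on mild heating, so C9=C10 and C9'=C10' beside the triple bonds stay untouched. The precursors are a ring A C20 phosphonium bromide, made without acid and kept as its C3 silyl ether, and a ring B C20 trienynal carrying the cis-3',4'-diol as a bis-silyl ether; both rings derive from (4R,6R)-actinol.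

Key step: step 16

Assumption: (E)-3-methylpent-2-en-4-yn-1-ol and triethyl 3-methyl-4-phosphonocrotonate are taken as catalogue chemicals; the target is read as the all-E (3R,3'S,4'R) triol, ring A being the 3-hydroxy ring and ring B the ring with the cis 3',4'-diol. TBS = tert-butyldimethylsilyl.

Step 1
Reactants: 1 (4R,6R)-4-hydroxy-2,2,6-trimethylcyclohexan-1-one (actinol)
Product: 2 (4R,6R)-4-(TBSO)-2,2,6-trimethylcyclohexan-1-one
Conditions: TBSCl, imidazole, DMF, rt
Reagents that add atoms: tert-butyldimethylsilyl chloride, CC(C)(C)[Si](C)(C)Cl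
Why: Silyl ether protection of the unhindered secondary alcohol should be clean, and the carbinol centre, which becomes C3 of ring A and C3' of ring B, is taken unchanged from the chiral pool so that neither ring needs an enantioselective step.

Step 2
Reactants: 2 silyl ether of actinol
Product: 4 (4R)-4-(TBSO)-2,6,6-trimethylcyclohex-1-en-1-yl trifluoromethanesulfonate, via lithium enolate 3 (not isolated)
Conditions: LiN(i-Pr)2, THF, −78 °C; PhNTf2, −78 °C → rt
Reagents that add atoms: N-phenylbis(trifluoromethanesulfonimide), O=S(=O)(N(c1ccccc1)S(=O)(=O)C(F)(F)F)C(F)(F)F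
Why: Enol triflate formation: the ketone can enolise only toward C6, so O-sulfonylation of enolate 3 should give a single tetrasubstituted vinyl triflate, the C6 centre being erased on purpose and the remote silyloxy group having no elimination pathway.

Step 3
Reactants: 5 (E)-3-methylpent-2-en-4-yn-1-ol
Product: 6 (E)-3-methylpent-2-en-4-ynal
Conditions: MnO2, CH2Cl2, rt; filtered and used as a cold concentrated solution
Reagents that add atoms: none
Why: MnO2 oxidation of a primary allylic alcohol should stop at the aldehyde and leave the E trisubstituted double bond and the terminal alkyne alone.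

Step 4
Reactants: 6 (E)-3-methylpent-2-en-4-ynal; 7 triethyl 3-methyl-4-phosphonocrotonate
Product: 9 ethyl (2E,4E,6E)-3,7-dimethylnona-2,4,6-trien-8-ynoate, via lithiated phosphonate 8 (not isolated)
Conditions: LiN(SiMe3)2, THF/DMPU, −78 °C; then 6, −78 → 0 °C
Reagents that add atoms: none
Why: Horner–Wadsworth–Emmons olefination with the vinylogous phosphonate anion 8 should form the new disubstituted double bond E and give mainly the 2E ester, any 2Z isomer being separable by chromatography at this small-molecule stage.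

Step 5
Reactants: 9 C11 trienynoate
Product: 10 (2E,4E,6E)-3,7-dimethylnona-2,4,6-trien-8-yn-1-ol
Conditions: i-Bu2AlH, CH2Cl2, −78 °C; aqueous KNaC4H4O6 work-up
Reagents that add atoms: none
Why: Ester reduction with i-Bu2AlH delivers hydride 1,2 to the conjugated ester and should give the primary allylic alcohol without touching the triene or the alkyne.

Step 6
Reactants: 4 ring A enol triflate; 10 C11 trienynol
Product: 11 (2E,4E,6E)-9-[(4R)-4-(TBSO)-2,6,6-trimethylcyclohex-1-en-1-yl]-3,7-dimethylnona-2,4,6-trien-8-yn-1-ol (ring A C20 alcohol)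
Conditions: Pd(PPh3)4 (cat.), CuI (cat.), i-Pr2NH, DMF, degassed, rt → 40 °C
Reagents that add atoms: none
Why: Sonogashira coupling of a cyclohexenyl triflate with a terminal enyne forms the C6–C7 bond under mild amine conditions that tolerate the free allylic alcohol and the silyl ether and do not touch any double-bond geometry.

Step 7
Reactants: 11 ring A C20 alcohol
Product: 13 {(2E,4E,6E)-9-[(4R)-4-(TBSO)-2,6,6-trimethylcyclohex-1-en-1-yl]-3,7-dimethylnona-2,4,6-trien-8-yn-1-yl}triphenylphosphonium bromide, via allylic bromide 12 (not isolated)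
Conditions: CBr4, PPh3, CH2Cl2, −20 °C; then further PPh3, 0 °C → rt
Reagents that add atoms: triphenylphosphine, c1ccccc1P(c1ccccc1)c1ccccc1; carbon tetrabromide, BrC(Br)(Br)Br
Why: Appel bromination followed by SN2 alkylation of PPh3 at the primary allylic carbon should give the salt under neutral conditions, so that no delocalised polyenyl cation arises to scramble the 9E and 13E bonds, while the retained C3 silyl ether leaves the primary alcohol as the only hydroxyl for the reagent.

Step 8
Reactants: 10 C11 trienynol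
Product: 14 tert-butyl{[(2E,4E,6E)-3,7-dimethylnona-2,4,6-trien-8-yn-1-yl]oxy}dimethylsilane
Conditions: TBSCl, imidazole, CH2Cl2, 0 °C → rt
Reagents that add atoms: tert-butyldimethylsilyl chloride, CC(C)(C)[Si](C)(C)Cl
Why: Silyl ether protection masks the only acidic O–H before acetylide formation and gives an ether that should survive the chromium oxidation of step 11.

Step 9
Reactants: 2 silyl ether of actinol
Product: 16 (4S)-4-(TBSO)-2,6,6-trimethylcyclohex-2-en-1-one, via silyl enol ether 15 (not isolated)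
Conditions: Me3SiOTf, Et3N, CH2Cl2, 0 °C → rt; solvent exchange; Pd(OAc)2 (stoichiometric), MeCN, rt
Reagents that add atoms: none
Why: Saegusa–Ito oxidation: soft enolisation with the silyl triflate and the amine converts the ketone, which can enolise only toward C6, directly into the single silyl enol ether 15, which is palladated by divalent palladium, and β-hydride elimination from the ring methylene should give the endocyclic 2-methyl enone, the carbinol centre being untouched (its label changes from R to S only through the priority rules).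

Step 10
Reactants: 14 C11 silyl ether; 16 ring enone
Product: 18 (4S)-4-(TBSO)-1-[(3E,5E,7E)-9-(TBSO)-3,7-dimethylnona-3,5,7-trien-1-yn-1-yl]-2,6,6-trimethylcyclohex-2-en-1-ol (both C1 epimers), via lithium acetylide 17 (not isolated)
Conditions: n-BuLi, THF, −78 °C; then 16, −78 → 0 °C
Reagents that add atoms: none
Why: 1,2-Addition of lithium acetylide 17 to the enone carbonyl, which has no α-hydrogen on its saturated side, should give the tertiary propargylic alcohol, and the new carbinol centre needs no control because step 11 removes it.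

Step 11
Reactants: 18 tertiary allylic alcohol
Product: 19 (6S)-6-(TBSO)-3-[(3E,5E,7E)-9-(TBSO)-3,7-dimethylnona-3,5,7-trien-1-yn-1-yl]-2,4,4-trimethylcyclohex-2-en-1-one
Conditions: [C5H5NH][CrO3Cl] (pyridinium chlorochromate), 4 Å molecular sieves, CH2Cl2, rt
Reagents that add atoms: pyridinium chlorochromate, [O-][Cr](=O)(=O)Cl.c1cc[nH+]cc1
Why: Babler–Dauben oxidative transposition: the chromate ester of the tertiary allylic alcohol undergoes a [3,3] shift to the ring CH terminus (C4') and is oxidised there, so both epimers of 18 should converge on the enone conjugated with the enyne, the carbonyl oxygen coming from chromate and the C3' centre staying intact under these non-basic conditions.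

Step 12
Reactants: 19 ring B 4'-ketone
Product: 20 (1R,6S)-6-(TBSO)-3-[(3E,5E,7E)-9-(TBSO)-3,7-dimethylnona-3,5,7-trien-1-yn-1-yl]-2,4,4-trimethylcyclohex-2-en-1-ol (cis 3',4' relationship)
Conditions: LiBH(s-Bu)3, THF, −78 °C; aqueous NH4Cl
Reagents that add atoms: none
Why: 1,2-Reduction of the β,β-disubstituted enone by a bulky trialkylborohydride should occur by equatorial approach to C4', the C3' silyloxy group being held pseudo-equatorial by the C1' gem-dimethyl group, which places the new hydroxyl cis to it (4'R, substrate control), and a 1,2-silyl shift in the alkoxide would be harmless because step 13 silylates whichever oxygen is free.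

Step 13
Reactants: 20 cis hydroxy silyl ether
Product: 21 tert-butyl{[(2E,4E,6E)-9-[(3R,4S)-3,4-bis(TBSO)-2,6,6-trimethylcyclohex-1-en-1-yl]-3,7-dimethylnona-2,4,6-trien-8-yn-1-yl]oxy}dimethylsilane
Conditions: TBSOTf, 2,6-lutidine, CH2Cl2, −78 → 0 °C
Reagents that add atoms: tert-butyldimethylsilyl trifluoromethanesulfonate, CC(C)(C)[Si](C)(C)OS(=O)(=O)C(F)(F)F
Why: Silyl ether protection of the hindered allylic secondary alcohol with the silyl triflate and a hindered base should proceed at low temperature without ionising the allylic C–O bond.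

Step 14
Reactants: 21 tris-silyl ether
Product: 22 (2E,4E,6E)-9-[(3R,4S)-3,4-bis(TBSO)-2,6,6-trimethylcyclohex-1-en-1-yl]-3,7-dimethylnona-2,4,6-trien-8-yn-1-ol
Conditions: HF·pyridine, pyridine, THF, 0 °C
Reagents that add atoms: none
Why: Selective desilylation: buffered fluoride should cleave the unhindered primary allylic silyl ether much faster than the two vicinal secondary ring ethers, which are shielded by the C5' methyl and the gem-dimethyl group.

Step 15
Reactants: 22 ring B C20 alcohol
Product: 23 (2E,4E,6E)-9-[(3R,4S)-3,4-bis(TBSO)-2,6,6-trimethylcyclohex-1-en-1-yl]-3,7-dimethylnona-2,4,6-trien-8-ynal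
Conditions: MnO2, CH2Cl2, rt
Reagents that add atoms: none
Why: MnO2 oxidation of the primary polyenylic alcohol should give the aldehyde under neutral conditions that leave the allylic C4' silyl ether and all double bonds unchanged.

Step 16
Reactants: 13 ring A C20 phosphonium bromide; 23 ring B C20 aldehyde
Product: 26 (all-E)-(3R,3'S,4'R)-3,3',4'-tris(TBSO)-7,8,7',8'-tetradehydro-β,β-carotene, via phosphorus ylide 24 (not isolated), via 15Z isomer 25 (not isolated)
Conditions: NaOMe, MeOH/CH2Cl2, 0 °C → rt, argon, dark; aqueous work-up; then heptane, 85 °C, dark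
Reagents that add atoms: none
Why: NaOMe deprotonates C15 of 13 to the semi-stabilised polyenyl ylide 24, which adds to the aldehyde carbon C15' of 23 to give an oxaphosphetane that collapses to the C15=C15' alkene and Ph3PO (Wittig olefination). The closest known reaction is the union of a retinyl-type phosphonium salt with a retinal-type aldehyde in C40 carotenoid synthesis. No ring is closed and no stereocentre is created; the three silyl ethers and both triple bonds are spectators under methoxide. The selectivity needed is E geometry at C15=C15': the Wittig gives an E/Z mixture, and because the 15Z isomer 25 is the sterically unencumbered central cis bond with the lowest rotational barrier of the chain, heating in heptane should convert it to the all-E isomer. Iodine, light and acid are excluded so that the C9=C10 and C9'=C10' bonds beside the triple bonds, whose Z forms are thermodynamically competitive in 7,8-didehydro chains, keep the E geometry brought in by the building blocks. The ylide sits on the ring A half because only that half lacks an ionisable allylic C–O bond, while the ring B half needs only a neutral MnO2 oxidation to become the aldehyde.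

Step 17
Reactants: 26 tris-silyl ether of the target
Product: 27 (all-E)-(3R,3'S,4'R)-7,8,7',8'-tetradehydro-β,β-carotene-3,3',4'-triol (target)
Conditions: Bu4NF, THF, rt, argon, dark; crystallisation from acetone/hexane
Reagents that add atoms: none
Why: Fluoride-induced desilylation cleaves the three Si–O bonds without acid, so the allylic C4' alcohol and the 9E and 9'E bonds should survive, and crystallisation should deliver the all-E triol.

Compound list
1 | (4R,6R)-4-hydroxy-2,2,6-trimethylcyclohexan-1-one (actinol) | CC1(C)C[C@H](O)C[C@@H](C)C1=O | starting material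
2 | (4R,6R)-4-(TBSO)-2,2,6-trimethylcyclohexan-1-one | CC1(C)C[C@H](O[Si](C)(C)C(C)(C)C)C[C@@H](C)C1=O | intermediate
3 | lithium (4R)-4-(TBSO)-2,6,6-trimethylcyclohex-1-en-1-olate | [Li]OC1=C(C)C[C@@H](O[Si](C)(C)C(C)(C)C)CC1(C)C | intermediate
4 | (4R)-4-(TBSO)-2,6,6-trimethylcyclohex-1-en-1-yl trifluoromethanesulfonate | FC(F)(F)S(=O)(=O)OC1=C(C)C[C@@H](O[Si](C)(C)C(C)(C)C)CC1(C)C | intermediate
5 | (E)-3-methylpent-2-en-4-yn-1-ol | OC/C=C(\C)C#C | starting material
6 | (E)-3-methylpent-2-en-4-ynal | O=C/C=C(\C)C#C | intermediate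
7 | triethyl 3-methyl-4-phosphonocrotonate, ethyl (E)-4-(diethoxyphosphoryl)-3-methylbut-2-enoate | CCOC(=O)/C=C(\C)CP(=O)(OCC)OCC | starting material
8 | lithiated phosphonate from 7 | CCOC(=O)/C=C(\C)C([Li])P(=O)(OCC)OCC | intermediate
9 | ethyl (2E,4E,6E)-3,7-dimethylnona-2,4,6-trien-8-ynoate | CCOC(=O)/C=C(C)/C=C/C=C(\C)C#C | intermediate
10 | (2E,4E,6E)-3,7-dimethylnona-2,4,6-trien-8-yn-1-ol | OC/C=C(C)/C=C/C=C(\C)C#C | intermediate
11 | (2E,4E,6E)-9-[(4R)-4-(TBSO)-2,6,6-trimethylcyclohex-1-en-1-yl]-3,7-dimethylnona-2,4,6-trien-8-yn-1-ol | OC/C=C(C)/C=C/C=C(\C)C#CC1=C(C)C[C@@H](O[Si](C)(C)C(C)(C)C)CC1(C)C | intermediate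
12 | allylic bromide of 11, {[(1R)-4-[(3E,5E,7E)-9-bromo-3,7-dimethylnona-3,5,7-trien-1-yn-1-yl]-3,5,5-trimethylcyclohex-3-en-1-yl]oxy}(tert-butyl)dimethylsilane | BrC/C=C(C)/C=C/C=C(\C)C#CC1=C(C)C[C@@H](O[Si](C)(C)C(C)(C)C)CC1(C)C | intermediate
13 | {(2E,4E,6E)-9-[(4R)-4-(TBSO)-2,6,6-trimethylcyclohex-1-en-1-yl]-3,7-dimethylnona-2,4,6-trien-8-yn-1-yl}triphenylphosphonium bromide | c1ccccc1[P+](c1ccccc1)(c1ccccc1)C/C=C(C)/C=C/C=C(\C)C#CC1=C(C)C[C@@H](O[Si](C)(C)C(C)(C)C)CC1(C)C.[Br-] | intermediate
14 | tert-butyl{[(2E,4E,6E)-3,7-dimethylnona-2,4,6-trien-8-yn-1-yl]oxy}dimethylsilane | CC(C)(C)[Si](C)(C)OC/C=C(C)/C=C/C=C(\C)C#C | intermediate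
15 | {[(4R)-4-(TBSO)-2,6,6-trimethylcyclohex-1-en-1-yl]oxy}trimethylsilane | C[Si](C)(C)OC1=C(C)C[C@@H](O[Si](C)(C)C(C)(C)C)CC1(C)C | intermediate
16 | (4S)-4-(TBSO)-2,6,6-trimethylcyclohex-2-en-1-one | O=C1C(C)=C[C@@H](O[Si](C)(C)C(C)(C)C)CC1(C)C | intermediate
17 | lithium acetylide of 14 | [Li]C#C/C(C)=C/C=C/C(C)=C/CO[Si](C)(C)C(C)(C)C | intermediate
18 | (4S)-4-(TBSO)-1-[(3E,5E,7E)-9-(TBSO)-3,7-dimethylnona-3,5,7-trien-1-yn-1-yl]-2,6,6-trimethylcyclohex-2-en-1-ol, both C1 epimers | OC1(C#C/C(C)=C/C=C/C(C)=C/CO[Si](C)(C)C(C)(C)C)C(C)=C[C@@H](O[Si](C)(C)C(C)(C)C)CC1(C)C | intermediate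
19 | (6S)-6-(TBSO)-3-[(3E,5E,7E)-9-(TBSO)-3,7-dimethylnona-3,5,7-trien-1-yn-1-yl]-2,4,4-trimethylcyclohex-2-en-1-one | O=C1C(C)=C(C#C/C(C)=C/C=C/C(C)=C/CO[Si](C)(C)C(C)(C)C)C(C)(C)C[C@@H]1O[Si](C)(C)C(C)(C)C | intermediate
20 | (1R,6S)-6-(TBSO)-3-[(3E,5E,7E)-9-(TBSO)-3,7-dimethylnona-3,5,7-trien-1-yn-1-yl]-2,4,4-trimethylcyclohex-2-en-1-ol | CC(C)(C)[Si](C)(C)OC/C=C(C)/C=C/C=C(\C)C#CC1=C(C)[C@@H](O)[C@@H](O[Si](C)(C)C(C)(C)C)CC1(C)C | intermediate
21 | tert-butyl{[(2E,4E,6E)-9-[(3R,4S)-3,4-bis(TBSO)-2,6,6-trimethylcyclohex-1-en-1-yl]-3,7-dimethylnona-2,4,6-trien-8-yn-1-yl]oxy}dimethylsilane | CC(C)(C)[Si](C)(C)OC/C=C(C)/C=C/C=C(\C)C#CC1=C(C)[C@@H](O[Si](C)(C)C(C)(C)C)[C@@H](O[Si](C)(C)C(C)(C)C)CC1(C)C | intermediate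
22 | (2E,4E,6E)-9-[(3R,4S)-3,4-bis(TBSO)-2,6,6-trimethylcyclohex-1-en-1-yl]-3,7-dimethylnona-2,4,6-trien-8-yn-1-ol | OC/C=C(C)/C=C/C=C(\C)C#CC1=C(C)[C@@H](O[Si](C)(C)C(C)(C)C)[C@@H](O[Si](C)(C)C(C)(C)C)CC1(C)C | intermediate
23 | (2E,4E,6E)-9-[(3R,4S)-3,4-bis(TBSO)-2,6,6-trimethylcyclohex-1-en-1-yl]-3,7-dimethylnona-2,4,6-trien-8-ynal | O=C/C=C(C)/C=C/C=C(\C)C#CC1=C(C)[C@@H](O[Si](C)(C)C(C)(C)C)[C@@H](O[Si](C)(C)C(C)(C)C)CC1(C)C | intermediate
24 | triphenylphosphonium ylide from 13 | c1ccccc1P(c1ccccc1)(c1ccccc1)=C/C=C(C)/C=C/C=C(\C)C#CC1=C(C)C[C@@H](O[Si](C)(C)C(C)(C)C)CC1(C)C | intermediate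
25 | (15Z)-(3R,3'S,4'R)-3,3',4'-tris(TBSO)-7,8,7',8'-tetradehydro-β,β-carotene | CC1=C(C#C/C(C)=C/C=C/C(C)=C/C=C\C=C(C)\C=C\C=C(/C)C#CC2=C(C)[C@@H](O[Si](C)(C)C(C)(C)C)[C@@H](O[Si](C)(C)C(C)(C)C)CC2(C)C)C(C)(C)C[C@H](O[Si](C)(C)C(C)(C)C)C1 | intermediate
26 | (all-E)-(3R,3'S,4'R)-3,3',4'-tris(TBSO)-7,8,7',8'-tetradehydro-β,β-carotene | CC1=C(C#C/C(C)=C/C=C/C(C)=C/C=C/C=C(C)/C=C/C=C(\C)C#CC2=C(C)[C@@H](O[Si](C)(C)C(C)(C)C)[C@@H](O[Si](C)(C)C(C)(C)C)CC2(C)C)C(C)(C)C[C@H](O[Si](C)(C)C(C)(C)C)C1 | intermediate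
27 | (all-E)-(3R,3'S,4'R)-7,8,7',8'-tetradehydro-β,β-carotene-3,3',4'-triol | CC1=C(C#C/C(C)=C/C=C/C(C)=C/C=C/C=C(C)/C=C/C=C(\C)C#CC2=C(C)[C@@H](O)[C@@H](O)CC2(C)C)C(C)(C)C[C@H](O)C1 | target

Total step count: 17.
Longest linear sequence: 12 steps (5 → 6 → 9 → 10 → 14 → 18 → 19 → 20 → 21 → 22 → 23 → 26 → 27; steps 3, 4, 5, 8 and 10 to 17).

Steps most likely to fail

Step 12: the hydride may be delivered to the wrong face of the C4' carbonyl (axial attack, giving the trans relationship), or conjugate reduction may compete. The fallback sets out from 19 and replaces face selection by inversion. Luche reduction (NaBH4, CeCl3, MeOH, −40 °C), where axial attack should prevail, would give the trans alcohol (1S,6S)-6-(TBSO)-3-[(3E,5E,7E)-9-(TBSO)-3,7-dimethylnona-3,5,7-trien-1-yn-1-yl]-2,4,4-trimethylcyclohex-2-en-1-ol F1. Mitsunobu esterification with 4-nitrobenzoic acid (PPh3, diisopropyl azodicarboxylate, toluene, 0 °C) would invert C4' to the cis 4-nitrobenzoate F2. Methanolysis (K2CO3, MeOH) would then rejoin the route at 20.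

Step 11: the chromate [3,3] shift may lose out to ionisation and dehydration of the tertiary propargylic alcohol, or the triene may be over-oxidised. The fallback sets out from 18 and separates transposition from oxidation. A catalytic 1,3-hydroxyl shift with Ph3SiOReO3 (Et2O, −50 → 0 °C), driven by conjugation of the new tetrasubstituted alkene with the enyne, should give the secondary allylic alcohol F3 as a mixture of C4' epimers. Oxidation of this mixture with MnO2 in CH2Cl2 would return to 19.

Step 16: the polyenyl ylide or the aldehyde may decompose under methoxide before they combine, so that conversion stays low. The fallback sets out from 11, keeps the C15=C15' disconnection and avoids both the allylic bromide and the ylide. Mitsunobu thioetherification with 2-mercaptobenzothiazole (PPh3, diisopropyl azodicarboxylate, THF, 0 °C) would give the benzothiazolyl sulfide F4. Oxidation with (NH4)6Mo7O24 and H2O2 (EtOH, 0 °C) would give the benzothiazolyl sulfone F5. Julia–Kocienski olefination of this sulfone with aldehyde 23 (KN(SiMe3)2, THF, −78 °C), followed by the same thermal equilibration in heptane, would arrive at 26.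

Further compounds
F1 | step 12 | (1S,6S)-6-(TBSO)-3-[(3E,5E,7E)-9-(TBSO)-3,7-dimethylnona-3,5,7-trien-1-yn-1-yl]-2,4,4-trimethylcyclohex-2-en-1-ol | CC(C)(C)[Si](C)(C)OC/C=C(C)/C=C/C=C(\C)C#CC1=C(C)[C@H](O)[C@@H](O[Si](C)(C)C(C)(C)C)CC1(C)C
F2 | step 12 | (1R,6S)-6-(TBSO)-3-[(3E,5E,7E)-9-(TBSO)-3,7-dimethylnona-3,5,7-trien-1-yn-1-yl]-2,4,4-trimethylcyclohex-2-en-1-yl 4-nitrobenzoate | CC(C)(C)[Si](C)(C)OC/C=C(C)/C=C/C=C(\C)C#CC1=C(C)[C@@H](OC(=O)c2ccc(cc2)[N+](=O)[O-])[C@@H](O[Si](C)(C)C(C)(C)C)CC1(C)C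
F3 | step 11 | (6S)-6-(TBSO)-3-[(3E,5E,7E)-9-(TBSO)-3,7-dimethylnona-3,5,7-trien-1-yn-1-yl]-2,4,4-trimethylcyclohex-2-en-1-ol, both C1 epimers | CC(C)(C)[Si](C)(C)OC/C=C(C)/C=C/C=C(\C)C#CC1=C(C)C(O)[C@@H](O[Si](C)(C)C(C)(C)C)CC1(C)C
F4 | step 16 | 2-{[(2E,4E,6E)-9-[(4R)-4-(TBSO)-2,6,6-trimethylcyclohex-1-en-1-yl]-3,7-dimethylnona-2,4,6-trien-8-yn-1-yl]sulfanyl}-1,3-benzothiazole | c1ccc2sc(SC/C=C(C)/C=C/C=C(\C)C#CC3=C(C)C[C@@H](O[Si](C)(C)C(C)(C)C)CC3(C)C)nc2c1
F5 | step 16 | 2-{[(2E,4E,6E)-9-[(4R)-4-(TBSO)-2,6,6-trimethylcyclohex-1-en-1-yl]-3,7-dimethylnona-2,4,6-trien-8-yn-1-yl]sulfonyl}-1,3-benzothiazole | c1ccc2sc(S(=O)(=O)C/C=C(C)/C=C/C=C(\C)C#CC3=C(C)C[C@@H](O[Si](C)(C)C(C)(C)C)CC3(C)C)nc2c1
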